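**Plan**

- Retrosynthesis: the O3 angelate and the O9 (E)-3-methylpent-2-enoate are cut first, then the C9–O bond (enolate oxidation), the C7–C11 bond (aldol with acetone) and, at the core, the C4–C5 bond of ring A.
- Enabling feature: ring A (C1–C5, C10) carries oxygen on C3 and a methyl on C4 next to quaternary C5, so it is a cyclopentanone (C1, C2, C3, C5, C10) widened by one CH(CH3) carbon set between C3 and C5; ring B (C5–C10) with C8=O and C9=C10 is the cyclohexenone of the Hajos–Parrish ketone.
- Forward: ring B and C5 are bought with (S)-Hajos–Parrish ketone. A two-carbon oxygenated unit is added to the five-ring ketone, and a 1,2-shift of C5 from the carbinol carbon (C3) to the sulfonate carbon (C4) turns the five-membered ring into ring A. C3–O, C7, C10–H and C9–O follow, and the two esters come last.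
- Stereochemistry: C5 from the starting ketone; the tertiary carbinol by α-face addition; the sulfonate carbon by chelation-controlled reduction; C4 by inversion in the shift; C3 by thermodynamic dissolving-metal reduction; C10 by Li/NH3 reduction (trans); C9 by α-face oxidation of the enol ether; C7 equatorial (epimerisable).

Key step: step 6

Assumption: angelic acid and (E)-3-methylpent-2-enoic acid are bought as single geometric isomers.
Conventions: hydrindanes carry indene numbering and decalins eremophilane numbering (ring A = C1–C5, C10; ring B = C5–C10); β is the face of the angular methyl (on C7a or C5), α the opposite face.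

**Step 1**
Reactants: 1 (S)-Hajos–Parrish ketone
Product: 2 enone 1,3-dithiolane of 1 (C3a=C4 retained; cyclopentanone free)
Conditions: HS(CH2)2SH, p-TsOH (cat.), AcOH, rt
Reagents that add atoms: ethane-1,2-dithiol (SCCS)
Why: Acid-catalysed thioketalisation is selective for the conjugated carbonyl, whose allyl-stabilised thionium intermediate forms readily while the cyclopentanone next to the quaternary carbon is hindered, so the enone is masked with its C=C in place and no stereocentre is touched.

**Step 2**
Reactants: 2 enone dithiolane; 3 ethyl vinyl ether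
Product: 6 (1S,7aS)-1-acetyl-1-hydroxy dithiolane (1β-OH; 1α-acetyl), via 1-ethoxyvinyllithium 4 (not isolated), via 1-ethoxyvinyl carbinol 5 (not isolated)
Conditions: 3, t-BuLi, THF, −78 → 0 °C; 2, −78 °C; then 1 M HCl, THF, 0 °C
Reagents that add atoms: water (O)
Why: Deprotonated ethyl vinyl ether is an acetyl anion equivalent whose 1,2-addition to the cyclopentanone takes place on the α face, anti to the 7a-methyl, which makes the new tertiary hydroxyl β (1S), and dilute acid then hydrolyses the enol ether to the methyl ketone while the dithiolane stays intact.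

**Step 3**
Reactants: 6 hydroxy ketone
Product: 7 (1S,7aS)-1-[(1R)-1-hydroxyethyl] diol (dithiolane retained)
Conditions: Zn(BH4)2, Et2O, −20 °C; 1 M HCl quench, 0 °C
Reagents that add atoms: none
Why: Chelation-controlled ketone reduction, in which Zn is held between the hydroxyl and carbonyl oxygens and the hydride enters from the side of the ring CH2 (C2) rather than past the quaternary C7a, which should set the (R) secondary carbinol.

**Step 4**
Reactants: 7 dithiolane diol
Product: 8 (1S,7aS)-1-hydroxy-1-[(1R)-1-hydroxyethyl]-7a-methyl-1,2,3,6,7,7a-hexahydro-5H-inden-5-one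
Conditions: MeI, CaCO3, MeCN/H2O (4:1), 45 °C
Reagents that add atoms: water (O)
Why: Alkylative dethioketalisation (S-methylation, then hydrolysis of the sulfonium ion, buffered by CaCO3) frees the enone without an oxidant, so the 1,2-diol, which hypervalent iodine reagents could cleave, is not at risk and no stereocentre changes.

**Step 5**
Reactants: 8 enone diol
Product: 9 (1R)-1-[(1S,7aS)-1-hydroxy-7a-methyl-5-oxo-hexahydroinden-1-yl]ethyl methanesulfonate
Conditions: MsCl, Et3N, CH2Cl2, −20 °C
Reagents that add atoms: methanesulfonyl chloride (CS(=O)(=O)Cl)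
Why: Sulfonylation distinguishes the secondary from the tertiary hydroxyl on steric grounds and takes place at oxygen with retention at the carbinol carbon, giving the β-hydroxy mesylate needed for the shift.

**Step 6**
Reactants: 9 hydroxy mesylate
Product: 11 (4R,5R)-4β,5β-dimethyloctal-9-ene-3,8-dione, via chloro(ethyl)aluminium alkoxide 10 (not isolated)
Conditions: Et2AlCl (3 equiv), CH2Cl2, −78 → −20 °C; 1 M HCl, 0 °C
Reagents that add atoms: none
Why: Et2AlCl turns the tertiary hydroxyl into the aluminium alkoxide 10, whose metal can also bind a sulfonyl oxygen, and as the mesylate leaves, the C3–C5 bond, antiperiplanar to the C4–O bond, moves to C4 while C3 becomes the carbonyl carbon, i.e. a semipinacol rearrangement whose closest known type is the organoaluminium-promoted 1,2-shift of β-mesyloxy alcohols. No ring is closed by cyclisation: ring A arises by ring enlargement, the five-membered ring C1–C2–C3–C5–C10 taking up C4 through a suprafacial 1,2-alkyl shift that forms the C4–C5 bond. C4 is the one new stereocentre and is set stereospecifically by inversion at the (R) sulfonate carbon, giving the 4β-methyl (4R) cis to the C5 methyl, while C5 migrates with retention. The step needs C5 and not the ring methylene C2 to migrate and needs the shift to outrun closure to the oxirane: with the side chain on the α face and (R) configured, the rotamer that keeps the small hydrogen between the two ring bonds holds the sulfonate anti to C5, the quaternary carbon is also the better migrating group, and an aluminium alkoxide is a poor nucleophile toward carbon. Work-up is cold and brief because C4 is now α to a ketone.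

**Step 7**
Reactants: 11 enedione
Product: 13 3α,8-bis(triethylsilyloxy)-4β,5β-dimethyl-10αH-octal-8-ene, via dilithium alkoxide enolate 12 (not isolated)
Conditions: Li (4.4 equiv), t-BuOH (2.2 equiv), NH3/THF, −78 °C; NH3 removed; Et3SiCl, Et3N, THF, −78 → 0 °C
Reagents that add atoms: chlorotriethylsilane (CC[Si](Cl)(CC)CC)
Why: Dissolving-metal reduction delivers the saturated C3 ketone under thermodynamic control to the equatorial 3α-alkoxide (hydride reagents would be steered to the axial epimer by the syn-axial C5 methyl), reduces the enone in the same operation to its C8(9) lithium enolate, which is shielded from further reduction, and silylation of both oxygens stores the enolate for step 8; the C10 hydrogen enters α, but this centre is removed again in step 8.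

**Step 8**
Reactants: 13 bis(silyl) compound
Product: 14 3α-(triethylsilyloxy)-4β,5β-dimethyloctal-9-en-8-one
Conditions: Pd(OAc)2 (1.1 equiv), MeCN, rt
Reagents that add atoms: none
Why: Saegusa–Ito oxidation, in which palladation of the silyl enol ether at C9 and β-hydride elimination of H10, the only hydrogen available, should return the 9-en-8-one regiospecifically with the C3 triethylsilyl ether untouched.

**Step 9**
Reactants: 14 silyloxy enone; 15 acetone
Product: 17 11-hydroxy-3α-(triethylsilyloxy)eremophil-9-en-8-one (7α side chain; 7β-H), via lithium dienolate 16 (not isolated)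
Conditions: LiN(iPr)2, THF, −78 °C; 15, −78 °C; AcOH, −78 °C
Reagents that add atoms: none
Why: Kinetic deprotonation of the cyclohexenone at the α' carbon C7 gives the cross-conjugated enolate, whose aldol addition to acetone should take place on the α face, away from the axial C5 methyl that is 1,3 to C7, placing the hydroxypropyl group equatorial (7α), the arrangement also favoured on equilibration.

**Step 10**
Reactants: 17 aldol adduct
Product: 19 3α-(triethylsilyloxy)eremophila-9,11-dien-8-one (7α-isopropenyl), via chlorosulfite 18 (not isolated)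
Conditions: SOCl2, pyridine, CH2Cl2, −30 °C
Reagents that add atoms: none
Why: Dehydration through the chlorosulfite with pyridine as base is an E2 process under kinetic control in which one of the six methyl hydrogens is removed rather than the single hindered H7, which should favour the non-conjugated isopropenyl group; no stereocentre is affected.

**Step 11**
Reactants: 19 isopropenyl enone
Product: 21 3α-(triethylsilyloxy)-8-(trimethylsilyloxy)-10αH-eremophila-8,11-diene, via lithium enolate 20 (not isolated)
Conditions: Li (2.2 equiv), t-BuOH (1.0 equiv), NH3/THF, −78 °C; NH3 removed; Me3SiCl, Et3N, THF, −78 → 0 °C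
Reagents that add atoms: chlorotrimethylsilane (C[Si](C)(C)Cl)
Why: Li/NH3 reduction of the octalenone with protonation at C10 from the α face, axial and anti to the C5 methyl, gives the trans-decalin, and the regiodefined C8(9) enolate is captured on oxygen as the trimethylsilyl enol ether while the isolated isopropenyl group and the silyl ether are inert.

**Step 12**
Reactants: 21 silyl enol ether
Product: 24 9α-hydroxy-3α-(triethylsilyloxy)-10αH-eremophil-11-en-8-one, via silyloxy epoxide 22 (not isolated), via α-silyloxy ketone 23 (not isolated)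
Conditions: mCPBA (1.05 equiv), hexane/CH2Cl2, −20 °C; then citric acid (cat.), MeOH, 0 °C
Reagents that add atoms: m-chloroperbenzoic acid (O=C(OO)c1cccc(Cl)c1)
Why: Rubottom oxidation, in which the electron-rich silyl enol ether is epoxidised much faster than the 1,1-disubstituted alkene and from the α face, since the axial C5 methyl is 1,3-diaxial to the β face of C9, and silyl migration followed by methanolysis of the trimethylsilyl ether gives the equatorial 9α-hydroxy ketone.

**Step 13**
Reactants: 24 hydroxy ketone; 25 (E)-3-methylpent-2-enoic acid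
Product: 26 9α-[(E)-3-methylpent-2-enoyloxy]-3α-(triethylsilyloxy)-10αH-eremophil-11-en-8-one
Conditions: DCC, DMAP (cat.), CH2Cl2, 0 °C → rt
Reagents that add atoms: none
Why: Steglich esterification acylates the only free hydroxyl under mild conditions, with the E geometry of the acid and the base-sensitive 7-isopropenyl ketone expected to survive catalytic DMAP at low temperature, and O-acylation leaves C9 unchanged.

**Step 14**
Reactants: 26 silyl ether ester
Product: 27 3α-hydroxy-9α-[(E)-3-methylpent-2-enoyloxy]-10αH-eremophil-11-en-8-one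
Conditions: HF·pyridine, pyridine, THF, 0 °C
Reagents that add atoms: none
Why: Buffered fluoride cleavage of the triethylsilyl ether is mild enough to leave the ester, the α-acyloxy ketone and the β,γ-unsaturated ketone as they are, and it frees the 3α-hydroxyl with retention.

**Step 15**
Reactants: 27 hydroxy ester; 28 angelic acid
Product: 30 CNP0301161.1 (target), via angelic 2,4,6-trichlorobenzoic anhydride 29 (not isolated)
Conditions: 28, 2,4,6-trichlorobenzoyl chloride, Et3N, toluene, rt; then 27, 70 °C
Reagents that add atoms: none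
Why: Yamaguchi esterification through the preformed mixed anhydride, run without a nucleophilic amine catalyst, should transfer the (Z)-2-methylbut-2-enoyl group to O3 without isomerisation to the tiglate and, being an O-acylation, keeps the 3α configuration.

**Compound list**

1 | (S)-Hajos–Parrish ketone, (7aS)-7a-methyl-2,3,7,7a-tetrahydro-1H-indene-1,5(6H)-dione | C[C@]12CCC(=O)C=C1CCC2=O | starting material
2 | (7aS)-5,5-(ethylenedithio)-7a-methyl-2,3,5,6,7,7a-hexahydro-1H-inden-1-one | C[C@]12CCC3(SCCS3)C=C1CCC2=O | intermediate
3 | ethyl vinyl ether | C=COCC | starting material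
4 | 1-ethoxyvinyllithium | [Li]C(=C)OCC | intermediate
5 | (1S,7aS)-1-(1-ethoxyvinyl)-5,5-(ethylenedithio)-7a-methyl-2,3,5,6,7,7a-hexahydro-1H-inden-1-ol (1β-OH) | C[C@]12CCC3(SCCS3)C=C1CC[C@@]2(O)C(=C)OCC | intermediate
6 | (1S,7aS)-1-acetyl-5,5-(ethylenedithio)-7a-methyl-2,3,5,6,7,7a-hexahydro-1H-inden-1-ol (1β-OH, 1α-acetyl) | C[C@]12CCC3(SCCS3)C=C1CC[C@@]2(O)C(C)=O | intermediate
7 | (1S,7aS)-5,5-(ethylenedithio)-1-[(1R)-1-hydroxyethyl]-7a-methyl-2,3,5,6,7,7a-hexahydro-1H-inden-1-ol | C[C@]12CCC3(SCCS3)C=C1CC[C@@]2(O)[C@@H](C)O | intermediate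
8 | (1S,7aS)-1-hydroxy-1-[(1R)-1-hydroxyethyl]-7a-methyl-1,2,3,6,7,7a-hexahydro-5H-inden-5-one | C[C@]12CCC(=O)C=C1CC[C@@]2(O)[C@@H](C)O | intermediate
9 | (1R)-1-[(1S,7aS)-1-hydroxy-7a-methyl-5-oxo-2,3,5,6,7,7a-hexahydro-1H-inden-1-yl]ethyl methanesulfonate | C[C@]12CCC(=O)C=C1CC[C@@]2(O)[C@@H](C)OS(C)(=O)=O | intermediate
10 | chloro(ethyl)aluminium alkoxide of 9 | C[C@]12CCC(=O)C=C1CC[C@@]2(O[Al](Cl)CC)[C@@H](C)OS(C)(=O)=O | intermediate
11 | (4R,5R)-4β,5β-dimethyloctal-9-ene-3,8-dione, (4aR,5R)-4a,5-dimethyl-4,4a,7,8-tetrahydronaphthalene-2,6(3H,5H)-dione | O=C1CC[C@]2(C)[C@@H](C)C(=O)CCC2=C1 | intermediate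
12 | dilithium 3α-alkoxide C8(9)-enolate of reduced 11 (10α-H) | C1C[C@]2(C)[C@@H](C)[C@H](O[Li])CC[C@H]2C=C1O[Li] | intermediate
13 | 3α,8-bis(triethylsilyloxy)-4β,5β-dimethyl-10αH-octal-8-ene | C1C[C@]2(C)[C@@H](C)[C@H](O[Si](CC)(CC)CC)CC[C@H]2C=C1O[Si](CC)(CC)CC | intermediate
14 | 3α-(triethylsilyloxy)-4β,5β-dimethyloctal-9-en-8-one | C1C[C@]2(C)[C@@H](C)[C@H](O[Si](CC)(CC)CC)CCC2=CC1=O | intermediate
15 | acetone | CC(C)=O | starting material
16 | lithium C7(8),C9(10)-dienolate of 14 | [Li]OC1=CC[C@]2(C)[C@@H](C)[C@H](O[Si](CC)(CC)CC)CCC2=C1 | intermediate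
17 | 11-hydroxy-3α-(triethylsilyloxy)eremophil-9-en-8-one (4β,5β-dimethyl, 7α-(2-hydroxypropan-2-yl)) | CC(C)(O)[C@@H]1C[C@]2(C)[C@@H](C)[C@H](O[Si](CC)(CC)CC)CCC2=CC1=O | intermediate
18 | chlorosulfite of 17 | CC(C)(OS(=O)Cl)[C@@H]1C[C@]2(C)[C@@H](C)[C@H](O[Si](CC)(CC)CC)CCC2=CC1=O | intermediate
19 | 3α-(triethylsilyloxy)eremophila-9,11-dien-8-one (7α-isopropenyl) | C=C(C)[C@@H]1C[C@]2(C)[C@@H](C)[C@H](O[Si](CC)(CC)CC)CCC2=CC1=O | intermediate
20 | lithium C8(9)-enolate of reduced 19 (10α-H) | C=C(C)[C@@H]1C[C@]2(C)[C@@H](C)[C@H](O[Si](CC)(CC)CC)CC[C@H]2C=C1O[Li] | intermediate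
21 | 3α-(triethylsilyloxy)-8-(trimethylsilyloxy)-10αH-eremophila-8,11-diene | C=C(C)[C@@H]1C[C@]2(C)[C@@H](C)[C@H](O[Si](CC)(CC)CC)CC[C@H]2C=C1O[Si](C)(C)C | intermediate
22 | 8α,9α-epoxide of 21 (8β-trimethylsilyloxy) | C=C(C)[C@@H]1C[C@]2(C)[C@@H](C)[C@H](O[Si](CC)(CC)CC)CC[C@H]2[C@@H]3O[C@]13O[Si](C)(C)C | intermediate
23 | 3α-(triethylsilyloxy)-9α-(trimethylsilyloxy)-10αH-eremophil-11-en-8-one | C=C(C)[C@@H]1C[C@]2(C)[C@@H](C)[C@H](O[Si](CC)(CC)CC)CC[C@H]2[C@H](O[Si](C)(C)C)C1=O | intermediate
24 | 9α-hydroxy-3α-(triethylsilyloxy)-10αH-eremophil-11-en-8-one | C=C(C)[C@@H]1C[C@]2(C)[C@@H](C)[C@H](O[Si](CC)(CC)CC)CC[C@H]2[C@H](O)C1=O | intermediate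
25 | (E)-3-methylpent-2-enoic acid | CC/C(C)=C/C(=O)O | starting material
26 | 9α-[(E)-3-methylpent-2-enoyloxy]-3α-(triethylsilyloxy)-10αH-eremophil-11-en-8-one | C=C(C)[C@@H]1C[C@]2(C)[C@@H](C)[C@H](O[Si](CC)(CC)CC)CC[C@H]2[C@H](OC(=O)/C=C(\C)CC)C1=O | intermediate
27 | 3α-hydroxy-9α-[(E)-3-methylpent-2-enoyloxy]-10αH-eremophil-11-en-8-one | C=C(C)[C@@H]1C[C@]2(C)[C@@H](C)[C@H](O)CC[C@H]2[C@H](OC(=O)/C=C(\C)CC)C1=O | intermediate
28 | angelic acid, (Z)-2-methylbut-2-enoic acid | C/C=C(/C)C(=O)O | starting material
29 | angelic 2,4,6-trichlorobenzoic anhydride | C/C=C(/C)C(=O)OC(=O)c1c(Cl)cc(Cl)cc1Cl | intermediate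
30 | CNP0301161.1, (3R,4R,5R,7S,9S,10R)-3α-angeloyloxy-9α-[(E)-3-methylpent-2-enoyloxy]-10αH-eremophil-11-en-8-one (4β,5β-dimethyl, 7α-isopropenyl) | C=C(C)[C@@H]1C[C@]2(C)[C@@H](C)[C@H](OC(=O)/C(C)=C\C)CC[C@H]2[C@H](OC(=O)/C=C(\C)CC)C1=O | target

**Step count**

Total: 15 steps. Longest linear sequence: 15 steps from 1; compounds 3, 15, 25 and 28 are used as bought.

**Steps most likely to fail**

Step 6 (key step). What may go wrong: ethyl transfer to, or unproductive complexation of, the free enone; closure of the alkoxide onto the sulfonate carbon; or partial migration of the ring methylene if the reacting rotamer is not the expected one. The fallback changes the activating group and the mode of activation. From 8, the secondary hydroxyl would be converted into the p-toluenesulfonate F1 (TsCl, pyridine, 0 °C). The shift would then be run without any organometallic, as a buffered ionising pinacol-type ring enlargement (LiClO4, CaCO3, THF, 50 °C). Here the neutral hydroxyl assists departure of the sulfonate, no metal alkoxide is present to close to the oxirane, and the more cation-like transition state accentuates the preference for the quaternary carbon. The sequence returns to the route at 11.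

Step 7. What may go wrong: protonation of the enolate during the reduction with over-reduction at C8, incomplete reduction of the C3 ketone, or its enolisation by lithium amide with erosion of the C4 configuration, so that the doubly silylated enol ether is not obtained cleanly. The fallback is kinetic reduction followed by inversion. From 11, LiBH(s-Bu)3 (THF, −78 °C) should reduce only the saturated ketone, from the open α face, to the axial 3β-alcohol F2. A Mitsunobu reaction (PPh3, DIAD, 4-nitrobenzoic acid, toluene) would invert C3 to the 3α-(4-nitrobenzoate) F3. Methanolysis (K2CO3, MeOH) would give the 3α-alcohol F4, and silylation (Et3SiCl, imidazole, DMF) rejoins the route at 14, bypassing 13.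

Step 10. What may go wrong: loss of H7 in competition with the methyl hydrogens, giving the conjugated isopropylidene isomer, or later drift of the isopropenyl double bond into conjugation. The fallback makes the conjugated isomer on purpose and deconjugates it. From 17, dehydration followed by base equilibration (SOCl2, pyridine; then DBU, CH2Cl2) would give the cross-conjugated 7(11),9-dienone F5. γ-Deprotonation at the methyl group syn to the carbonyl (LiN(iPr)2, THF, −78 °C) and kinetic protonation of the extended enolate at the α carbon C7 (AcOH, −78 °C) is the known deconjugation of α-isopropylidene ketones and returns to the route at 19.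

**Further compounds**

F1 | step 6 | (1R)-1-[(1S,7aS)-1-hydroxy-7a-methyl-5-oxo-2,3,5,6,7,7a-hexahydro-1H-inden-1-yl]ethyl 4-methylbenzenesulfonate | C[C@]12CCC(=O)C=C1CC[C@@]2(O)[C@@H](C)OS(=O)(=O)c1ccc(C)cc1
F2 | step 7 | 3β-hydroxy-4β,5β-dimethyloctal-9-en-8-one | C1C[C@]2(C)[C@@H](C)[C@@H](O)CCC2=CC1=O
F3 | step 7 | 3α-(4-nitrobenzoyloxy)-4β,5β-dimethyloctal-9-en-8-one | C1C[C@]2(C)[C@@H](C)[C@H](OC(=O)c3ccc(cc3)[N+](=O)[O-])CCC2=CC1=O
F4 | step 7 | 3α-hydroxy-4β,5β-dimethyloctal-9-en-8-one | C1C[C@]2(C)[C@@H](C)[C@H](O)CCC2=CC1=O
F5 | step 10 | 3α-(triethylsilyloxy)eremophila-7(11),9-dien-8-one | CC(C)=C1C[C@]2(C)[C@@H](C)[C@H](O[Si](CC)(CC)CC)CCC2=CC1=O
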